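(The data were computed with made-up constants; noise was put on by code.)

A rate constant multiplies the catalyst that is working, so before any constant there is a subtraction to make.

in all of them: impurity 1.8 mM
- blue: starting material 2 M; free catalyst 1.3 mM; run made earlier
- green: starting material 2 M; free catalyst 3 mM; run made earlier
- flask: starting material 2.0 M; free catalyst 2.0 mM; time 2.0 d

| run | time / h | starting material / % | target / % |
|---|---|---|---|
| blue | 2.00 | 36 | 53 |
| blue | 6.00 | 27 | 56 |
| blue | 10.0 | 23 | 56 |
| blue | 15.0 | 24 | 54 |
| blue | 25.0 | 20 | 55 |
| blue | 30.0 | 24 | 56 |
| blue | 40.0 | 24 | 54 |
| green | 6.00 | 4 | 92 |
| green | 12.0 | 4 | 95 |
| green | 15.0 | 10 | 91 |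
| green | 20.0 | 2 | 89 |
| green | 30.0 | 3 | 93 |
| green | 40.0 | 2 | 91 |

(each reading ± 2 percentage points)

- why nothing more happens at 2.0 d, or that something still does (no working catalyst is left / forward and back rates have come level / all of the starting material has reacted / it is still moving)
- conversion of starting material at 2.0 d
- amount of target at 2.0 d, in percent of the starting material charged
- amount of isomer of the product at 2.0 d, in percent of the starting material charged

- the analysis behind the earlier runs scatters by 2 percentage points, standard deviation
- the reaction counts as stopped when no species that holds the starting material changes by six tenths of a point or more over the second half of the time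

The blue run stands still near 24% starting material, more than the 2% of the green run, so blue's stop is no balance of forward and back. Blue was charged with less free catalyst than impurity and green with more, which reads as impurity removing catalyst one for one. Impurity is then the limiting reagent of that loss in green and in the flask. Free catalyst charged minus impurity charged gives the flask 0.200 mM, its catalyst excess. The same subtraction gives −0.500 mM for blue and 1.20 mM for green.

The flask was charged with more free catalyst than impurity, so it should keep turning over, but its excess is smaller than green's. Green supplies the speed. With a steady catalyst amount the fall is pseudo-first-order, and green's 4% after 6.00 h gives an estimated rate of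

0.536 h⁻¹

Scaled by excess, the flask gets

0.0894 h⁻¹

Over 2.0 d, in powers of ten, that is

1.86

That is more than the 1.70 powers of ten from the charge down to green's last reading, so this reckoning brings the flask to balance and places it with green, at target near 91%. The unread rest of 7.00%, counted as isomer, carries the scatter of the readings.

The forecast also expects forward and back rates have come level, but gives conversion 97%, target 87% and isomer 10%, holding that “isomer should land between the two”. Its target is lower and its isomer higher than this reckoning's.

The flask gives forward and back rates have come level, with conversion 96.1%, target 92.8% and isomer 3.29%.

    starting material + free catalyst ⇌ target + free catalyst, rate k1*[starting material]*[free catalyst] forward; the back reaction follows from the equilibrium constant (K = 24.0, k = 2.20 M⁻¹ s⁻¹)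
    starting material ⇌ isomer of the product (K = 0.850, k = 4.10 × 10⁻⁵ s⁻¹)
    free catalyst + impurity → spent catalyst (k = 3.30 M⁻¹ s⁻¹)
    2 free catalyst ⇌ resting dimer, settled at all times (K = 910 M⁻¹)

In the flask, target already stood at 91.2% after 0.100 d, a time shorter than the 0.20 d forward half-life of starting material by the isomer step alone. The neighbour charged with 3.10 mM impurity, more than its free catalyst, has an excess of −1.10 mM, and that surplus of impurity is 35.5% of its impurity charge. After 2.00 d that neighbour holds 0% free catalyst, 35.5% of its impurity, 48.7% target and 23.6% isomer.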